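All runs were generated by integration with constants of no real substance, noise included.

Take the time of reading first: 1.0 h lies 2.40 times as far out as the last midnight reading, so the flask has to be carried forward by hand.

| setting | midnight | dusk | flask |
|---|---|---|---|
| starting material | 20 mM | 40 mM | 20 mM |
| gas phase | 9.9 mM (held) | 9.9 mM (held) | 9.9 mM (held) |
| remark | the very flask that is asked about, followed so far | run made earlier |  |
| time |  |  | 1.0 h |

- midnight (time / min: target / %, starting material / %): 6.00: 3, 99; 12.0: 6, 92; 20.0: 8, 87; 25.0: 15, 83
- dusk (time / min: target / %, starting material / %): 2.00: 1, 99; 4.00: 4, 98; 10.0: 0, 96; 25.0: 6, 79

(standard deviation of a reading: 1.5 percentage points)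

- at the start none of the gas phase is in solution

- how much target there is at 1.0 h, in percent of the starting material charged
- the change that raises the amount of target at 1.0 h, in percent of the starting material charged most ("none" if none brings more than 2 percentage points) (epsilon / beta / none)
- amount of target at 1.0 h, in percent of the starting material charged, after epsilon

- epsilon: doubling the transfer coefficient of the gas phase, all else as stated
- beta: doubling the saturation concentration of gas phase, all else as stated

Start with the loss. The midnight flask lost 17.0% of its starting material by 25.0 min, so at that pace 40.8% is gone at 1.0 h. Now pool the midnight readings from 12.0 min on: the target found per starting material lost is 0.763. Call this reading the keep, a selectivity. Multiply, and the estimate for the target is 31.1%.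

Test the link. The dusk flask keeps 0.286 at 25.0 min, less than the midnight flask, so the keep is no constant and the product is weak. Reforge it: skip the loss and carry the target itself. Together the two runs make 0.108 mM min⁻¹ of target, which gives 32.4% in this flask at 1.0 h. Commit to that.

The forecast says 29%, below my figure, with beta as the best change and 45% after epsilon, on the ground that “Doubling saturation raises both the driving force and the dissolved level”.

The flask gives 28.0%. Change beta adds 19 percentage points and epsilon adds 5.4 points, reaching 33.4%, so the forecast's epsilon figure stands 12 points too high.

    starting material → side product A (k = 1.68 × 10⁻⁵ s⁻¹)
    starting material + target → side product B (k = 0.0154 L mol⁻¹ s⁻¹)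
    gas phase ⇌ dissolved gas, rate k3*(csat - [dissolved gas]) (kL = 0.00107 s⁻¹)
    starting material + dissolved gas → target (k = 0.0256 L mol⁻¹ s⁻¹)

This flask is not at rest at 1.00 h: 47% of the starting material stands, and its keep is 0.525, down from 0.631 at 0.500 h. Read at 1.50 h, the same flask keeps 0.474. At 10.0 h the starting material stands at 0%, [dissolved gas] has reached 9.90 mM, and the keep is 0.430. Over that long stretch the flask keeps 0.322 of what it loses, adding 15 points of target and 29 points of side product B.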